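**Plan**

- Numbering: ring B = C1–C6 (C2–Br, C3 carbinol with its methyl, spiro C6); ring A = C6–C11 (C7 carries the exocyclic CH2, C10–Br, C11 = CMe2).
- Enabling feature: in ring A the quaternary carbons C6 and C11 are neighbours, and C7, also bonded to C6, is sp2 (a ketone in disguise). A five-membered C7 carbinol that contains C11 can therefore pass C11 across to an electron-poor C6 and become ring A.
- Retrosynthetic cuts, in order: C7=CH2; C2–Br/C3–O (bromo-ketalisation of C2=C3 by the C7 oxygen); C10–Br (from C10–O with inversion); C5–O; C6–C11 (semipinacol shift at the C5–C6 epoxide); C6–C7 (dienyl–cerium plus cyclopentanone); the two ring-B bonds of an isoprene/alkyne [4+2].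
- Forward: ring B is made first by cobalt-catalysed [4+2] and joined at C6–C7 to a silyloxy cyclopentanone; ring A then arises by five-to-six ring enlargement. A temporary C7–O–C3 bridge is the only other ring event.
- Stereochemistry: C10 from CBS reduction, relayed to C7 (addition anti to the silyloxy group), to the epoxide (hydroxyl-directed) and to C6 (migration anti to C6–O); C2/C3 from internal anti delivery of the C7 oxygen; C10–Br by SN2 inversion.

Key step: step 7

**Step 1**
Reactants: 1 2,2-dimethylcyclopentane-1,3-dione
Product: 2 (R)-3-hydroxy-2,2-dimethylcyclopentan-1-one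
Conditions: (S)-Me-CBS oxazaborolidine [(S)-1-methyl-3,3-diphenyltetrahydro-1H,3H-pyrrolo[1,2-c][1,3,2]oxazaborole] (20 mol%), catecholborane (1.1 equiv), PhNEt2, toluene, −78 °C; MeOH quench
Reagents that add atoms: none
Why: Corey–Bakshi–Shibata reduction desymmetrises the achiral dione by enantioface-selective hydride delivery to one carbonyl, the quaternary α-carbon acting as the large substituent so that the (S)-catalyst should give the (R)-carbinol, and one equivalent of a one-hydride borane should stop at the hydroxy ketone.

**Step 2**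
Reactants: 2 (R)-3-hydroxy-2,2-dimethylcyclopentan-1-one
Product: 3 (R)-3-[(tert-butyldimethylsilyl)oxy]-2,2-dimethylcyclopentan-1-one
Conditions: TBSCl, imidazole, DMF, rt
Reagents that add atoms: tert-butyldimethylsilyl chloride, CC(C)(C)[Si](C)(C)Cl
Why: Imidazole-promoted silyl ether formation protects the alcohol against the organometallic step and supplies the bulk that later steers addition to the ketone, without touching the stereocentre.

**Step 3**
Reactants: 4 isoprene; 5 trimethylsilylacetylene
Product: 6 trimethyl(4-methylcyclohexa-1,4-dien-1-yl)silane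
Conditions: CoBr2(dppe) (5 mol%; dppe = Ph2PCH2CH2PPh2), Zn (10 mol%), ZnI2 (10 mol%), CH2Cl2, rt
Reagents that add atoms: none
Why: Zinc reduces the divalent cobalt precatalyst to monovalent cobalt, which mediates a neutral Diels–Alder-type [4+2] cycloaddition of the unactivated alkyne with the diene; the bisphosphine ligand should favour the 1,4-(para) regioisomer, and the product is the non-conjugated 1,4-diene.

**Step 4**
Reactants: 6 trimethyl(4-methylcyclohexa-1,4-dien-1-yl)silane
Product: 7 1-iodo-4-methylcyclohexa-1,4-diene
Conditions: N-iodosuccinimide, (CF3)2CHOH, 0 °C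
Reagents that add atoms: N-iodosuccinimide, O=C1CCC(=O)N1I
Why: Ipso-iododesilylation of the vinylsilane (electrophilic substitution through a β-silyl cation) should outpace attack on the plain trisubstituted alkene because loss of silicon is irreversible, and the ring geometry is fixed.

**Step 5**
Reactants: 7 1-iodo-4-methylcyclohexa-1,4-diene; 3 (R)-3-[(tert-butyldimethylsilyl)oxy]-2,2-dimethylcyclopentan-1-one
Product: 10 (1R,3R)-3-[(tert-butyldimethylsilyl)oxy]-2,2-dimethyl-1-(4-methylcyclohexa-1,4-dien-1-yl)cyclopentan-1-ol, via dienyllithium 8 (not isolated), via dienylcerium dichloride 9 (not isolated)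
Conditions: t-BuLi (2 equiv), THF, −78 °C; CeCl3 (anhydrous), −78 °C; then 3, −78 → −40 °C
Reagents that add atoms: none
Why: Iodine–lithium exchange and transmetalation give an organocerium reagent whose 1,2-carbonyl addition tolerates the hindered, enolisable ketone, and approach from the face opposite the C10 silyloxy group should place the new C7 hydroxyl cis to it (C7 R).

**Step 6**
Reactants: 10 (1R,3R)-3-[(tert-butyldimethylsilyl)oxy]-2,2-dimethyl-1-(4-methylcyclohexa-1,4-dien-1-yl)cyclopentan-1-ol
Product: 11 (1S,3R)-3-[(tert-butyldimethylsilyl)oxy]-2,2-dimethyl-1-[(1R,6S)-4-methyl-7-oxabicyclo[4.1.0]hept-3-en-1-yl]cyclopentan-1-ol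
Conditions: VO(acac)2 (5 mol%), t-BuOOH (1.5 equiv), CH2Cl2, 0 °C → rt
Reagents that add atoms: tert-butyl hydroperoxide, CC(C)(C)OO
Why: Hydroxyl-directed vanadium-catalysed epoxidation touches only the allylic C5=C6 alkene, and the oxygen should arrive on the face exposed in the rotamer that keeps the bulky C11 away from C1 (minimal A(1,2) strain), giving the (5S,6R)-epoxide syn to the C7 hydroxyl.

**Step 7**
Reactants: 11 (1S,3R)-3-[(tert-butyldimethylsilyl)oxy]-2,2-dimethyl-1-[(1R,6S)-4-methyl-7-oxabicyclo[4.1.0]hept-3-en-1-yl]cyclopentan-1-ol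
Product: 12 (5S,6S,10R)-10-[(tert-butyldimethylsilyl)oxy]-5-hydroxy-3,11,11-trimethylspiro[5.5]undec-2-en-7-one
Conditions: BF3·OEt2 (0.5 equiv), CH2Cl2, −78 °C
Reagents that add atoms: none
Why: BF3 binds the epoxide oxygen and the C6–O bond at the fully substituted carbon ionises while the anti-periplanar C7–C11 bond shifts to C6 and the C7 hydroxyl collapses to the ketone, which is the Lewis-acid semipinacol rearrangement of a tertiary 2,3-epoxy alcohol. Ring A is closed not by cyclisation but by a 1,2-alkyl shift that enlarges the cyclopentanol to the six-membered ketone, and the same shift forges the C6–C11 bond between the two quaternary carbons. The new stereocentre C6 is set by stereospecific inversion at the epoxide carbon, so it is controlled by the epoxide configuration (relayed from C10 through C7), while C5 keeps its oxygen with retention. The step needs C11 and not C8 to migrate: C11 is the more substituted, better migrating carbon, and the rotamer of least A(1,2) strain, held by the hydrogen bond between the syn hydroxyl and the epoxide, already places C11 anti to the C6–O bond. It also needs the shift to outrun proton loss from the doubly allylic C1, which the concerted low-temperature pathway should secure; once C6 is quaternary, ring B can no longer aromatise.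

**Step 8**
Reactants: 12 (5S,6S,10R)-10-[(tert-butyldimethylsilyl)oxy]-5-hydroxy-3,11,11-trimethylspiro[5.5]undec-2-en-7-one
Product: 13 O-[(5S,6S,10R)-10-[(tert-butyldimethylsilyl)oxy]-3,11,11-trimethyl-7-oxospiro[5.5]undec-2-en-5-yl] O-phenyl carbonothioate
Conditions: PhOC(S)Cl, pyridine, DMAP (cat.), CH2Cl2, 0 °C → rt
Reagents that add atoms: O-phenyl chlorothionoformate, S=C(Cl)Oc1ccccc1
Why: Acylation of the secondary C5 alcohol to a thionocarbonate under mild amine base prepares the radical deoxygenation and avoids the strong base that could trigger retro-aldol cleavage of the β-hydroxy ketone.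

**Step 9**
Reactants: 13 O-[(5S,6S,10R)-10-[(tert-butyldimethylsilyl)oxy]-3,11,11-trimethyl-7-oxospiro[5.5]undec-2-en-5-yl] O-phenyl carbonothioate
Product: 14 (6S,10R)-10-[(tert-butyldimethylsilyl)oxy]-3,11,11-trimethylspiro[5.5]undec-2-en-7-one
Conditions: Bu3SnH (3 equiv, 0.5 M), (PhSe)2 (10 mol%), AIBN (azobisisobutyronitrile), toluene, 80 °C
Reagents that add atoms: none
Why: Barton–McCombie deoxygenation removes the C5 oxygen through the secondary C5 radical, and the high stannane concentration with PhSeH formed in situ should supply hydrogen fast enough to forestall a 1,2-acyl shift towards C7 or closure onto C2=C3; C6 is not affected.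

**Step 10**
Reactants: 14 (6S,10R)-10-[(tert-butyldimethylsilyl)oxy]-3,11,11-trimethylspiro[5.5]undec-2-en-7-one
Product: 15 (6S,10R)-10-hydroxy-3,11,11-trimethylspiro[5.5]undec-2-en-7-one
Conditions: HF (48% aq.), MeCN, rt
Reagents that add atoms: none
Why: Fluoride-driven cleavage of the hindered silyl ether (Si–F bond formation) frees the C10 alcohol without basic conditions and leaves the ketone and the alkene alone.

**Step 11**
Reactants: 15 (6S,10R)-10-hydroxy-3,11,11-trimethylspiro[5.5]undec-2-en-7-one
Product: 16 (6S,10S)-10-bromo-3,11,11-trimethylspiro[5.5]undec-2-en-7-one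
Conditions: CBr4, P(n-C8H17)3, toluene, 70 °C
Reagents that add atoms: carbon tetrabromide, BrC(Br)(Br)Br
Why: Appel deoxybromination turns the alcohol into an oxyphosphonium ion that bromide displaces by SN2 with inversion, (10R)-O to (10S)-Br, the small nucleophilic trialkylphosphine being chosen for the neopentylic site; only a stereospecific substitution can define C10, because C1 and C5 make the two faces of ring A nearly alike.

**Step 12**
Reactants: 16 (6S,10S)-10-bromo-3,11,11-trimethylspiro[5.5]undec-2-en-7-one
Product: 18 (2R,3R,6S,7S,10S)-2,10-dibromo-7-methoxy-3,11,11-trimethyl-3,7-epoxyspiro[5.5]undecane, via methyl hemiketal 17 (not isolated)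
Conditions: N-bromosuccinimide, MeOH, 0 °C
Reagents that add atoms: N-bromosuccinimide, O=C1CCC(=O)N1Br; methanol, CO
Why: In this bromo-etherification (bromoketalisation) the hemiketal hydroxyl on C7 opens the bromonium ion at the tertiary C3 from its own face, closing a 2-oxabicyclo[2.2.2]octane cage just as α-terpineol gives bromocineole, so the C3 oxygen ends cis to C7 and the C2 bromine anti to it (2R,3R), and only the bromonium ion on the face opposite C7 can be captured internally.

**Step 13**
Reactants: 18 (2R,3R,6S,7S,10S)-2,10-dibromo-7-methoxy-3,11,11-trimethyl-3,7-epoxyspiro[5.5]undecane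
Product: 20 (2R,3R,6S,10S)-2,10-dibromo-3-hydroxy-3,11,11-trimethylspiro[5.5]undecan-7-one, via bridged hemiketal 19 (not isolated)
Conditions: 1 M HCl, THF, rt
Reagents that add atoms: water, O
Why: Acid-catalysed ketal hydrolysis expels methanol from C7, and the bridged hemiketal should open to the δ-hydroxy ketone because ring B relaxes from a boat to a chair with a diequatorial bromohydrin; the C3–O bond is never broken, so C2 and C3 are retained.

**Step 14**
Reactants: 20 (2R,3R,6S,10S)-2,10-dibromo-3-hydroxy-3,11,11-trimethylspiro[5.5]undecan-7-one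
Product: 21 (2R,3R,6R,10S)-2,10-dibromo-3,11,11-trimethyl-7-methylidenespiro[5.5]undecan-3-ol
Conditions: Cp2TiMe2 (4 equiv), toluene–THF, 65 °C, dark
Reagents that add atoms: dimethyltitanocene, C[Ti](C)(C1C=CC=C1)C1C=CC=C1
Why: Petasis methylenation (Cp2Ti=CH2 formed thermally, oxatitanacyclobutane, loss of the titanium oxide) converts the hindered C7 ketone next to the spiro carbon into the exocyclic alkene under non-basic conditions, so neither epoxide closure of the bromohydrin nor elimination of the bromides is expected, and excess reagent absorbs the free tertiary hydroxyl.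

**Compound list**

1 | 2,2-dimethylcyclopentane-1,3-dione | CC1(C)C(=O)CCC1=O | starting material
2 | (R)-3-hydroxy-2,2-dimethylcyclopentan-1-one | O=C1CC[C@@H](O)C1(C)C | intermediate
3 | (R)-3-[(tert-butyldimethylsilyl)oxy]-2,2-dimethylcyclopentan-1-one | O=C1CC[C@@H](O[Si](C)(C)C(C)(C)C)C1(C)C | intermediate
4 | isoprene | C=CC(C)=C | starting material
5 | trimethylsilylacetylene | C#C[Si](C)(C)C | starting material
6 | trimethyl(4-methylcyclohexa-1,4-dien-1-yl)silane | C[Si](C)(C)C1=CCC(C)=CC1 | intermediate
7 | 1-iodo-4-methylcyclohexa-1,4-diene | IC1=CCC(C)=CC1 | intermediate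
8 | (4-methylcyclohexa-1,4-dien-1-yl)lithium | [Li]C1=CCC(C)=CC1 | intermediate (not isolated)
9 | dichloro(4-methylcyclohexa-1,4-dien-1-yl)cerium | Cl[Ce](Cl)C1=CCC(C)=CC1 | intermediate (not isolated)
10 | (1R,3R)-3-[(tert-butyldimethylsilyl)oxy]-2,2-dimethyl-1-(4-methylcyclohexa-1,4-dien-1-yl)cyclopentan-1-ol (hydroxyl cis to the silyloxy group; C7 R, C10 R) | O[C@]1(CC[C@@H](O[Si](C)(C)C(C)(C)C)C1(C)C)C2=CCC(C)=CC2 | intermediate
11 | (1S,3R)-3-[(tert-butyldimethylsilyl)oxy]-2,2-dimethyl-1-[(1R,6S)-4-methyl-7-oxabicyclo[4.1.0]hept-3-en-1-yl]cyclopentan-1-ol (C5 S, C6 R, C7 S, C10 R) | O[C@]1(CC[C@@H](O[Si](C)(C)C(C)(C)C)C1(C)C)[C@]23O[C@H]2CC(C)=CC3 | intermediate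
12 | (5S,6S,10R)-10-[(tert-butyldimethylsilyl)oxy]-5-hydroxy-3,11,11-trimethylspiro[5.5]undec-2-en-7-one (C5 hydroxyl cis to C7) | O=C1CC[C@@H](O[Si](C)(C)C(C)(C)C)C(C)(C)[C@@]12[C@@H](O)CC(C)=CC2 | intermediate
13 | O-[(5S,6S,10R)-10-[(tert-butyldimethylsilyl)oxy]-3,11,11-trimethyl-7-oxospiro[5.5]undec-2-en-5-yl] O-phenyl carbonothioate | O=C1CC[C@@H](O[Si](C)(C)C(C)(C)C)C(C)(C)[C@@]12[C@@H](OC(=S)Oc3ccccc3)CC(C)=CC2 | intermediate
14 | (6S,10R)-10-[(tert-butyldimethylsilyl)oxy]-3,11,11-trimethylspiro[5.5]undec-2-en-7-one | O=C1CC[C@@H](O[Si](C)(C)C(C)(C)C)C(C)(C)[C@@]12CCC(C)=CC2 | intermediate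
15 | (6S,10R)-10-hydroxy-3,11,11-trimethylspiro[5.5]undec-2-en-7-one | O=C1CC[C@@H](O)C(C)(C)[C@@]12CCC(C)=CC2 | intermediate
16 | (6S,10S)-10-bromo-3,11,11-trimethylspiro[5.5]undec-2-en-7-one | O=C1CC[C@H](Br)C(C)(C)[C@@]12CCC(C)=CC2 | intermediate
17 | (6S,7R,10S)-10-bromo-7-methoxy-3,11,11-trimethylspiro[5.5]undec-2-en-7-ol (methyl hemiketal) | CO[C@]1(O)CC[C@H](Br)C(C)(C)[C@@]12CCC(C)=CC2 | intermediate (not isolated)
18 | (2R,3R,6S,7S,10S)-2,10-dibromo-7-methoxy-3,11,11-trimethyl-3,7-epoxyspiro[5.5]undecane (oxygen bridge C7–O–C3; C7 anomer shown is the one expected at equilibrium, and either anomer gives 20) | CO[C@]1(O3)CC[C@H](Br)C(C)(C)[C@@]12CC[C@]3(C)[C@H](Br)C2 | intermediate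
19 | (2R,3R,6S,7S,10S)-2,10-dibromo-3,11,11-trimethyl-3,7-epoxyspiro[5.5]undecan-7-ol (bridged hemiketal) | O[C@]1(O3)CC[C@H](Br)C(C)(C)[C@@]12CC[C@]3(C)[C@H](Br)C2 | intermediate (not isolated)
20 | (2R,3R,6S,10S)-2,10-dibromo-3-hydroxy-3,11,11-trimethylspiro[5.5]undecan-7-one | O=C1CC[C@H](Br)C(C)(C)[C@@]12CC[C@@](C)(O)[C@H](Br)C2 | intermediate
21 | (2R,3R,6R,10S)-2,10-dibromo-3,11,11-trimethyl-7-methylidenespiro[5.5]undecan-3-ol | C=C1CC[C@H](Br)C(C)(C)[C@@]12CC[C@@](C)(O)[C@H](Br)C2 | target

**Step count and risks**

Total step count: 14. Longest linear sequence: 12 steps (steps 1, 2 and 5–14, or equally steps 3–14).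

The three steps most likely to fail:

Step 11. The oxyphosphonium ion at the neopentylic C10 may lose a proton from C9, or suffer a 1,2-methyl shift from C11, faster than bromide can reach the hindered backside; transannular participation of the C7 carbonyl oxygen could also erode the inversion. Fallback: activation and displacement are separated. Starting from alcohol 15, Tf2O and pyridine in CH2Cl2 at −40 °C give the isolated (6S,10R)-triflate F1. This is then exposed in the cold to Bu4NBr in toluene, so that the much better leaving group is displaced bimolecularly at or below 0 °C, under the temperature at which ionisation sets in. The route is rejoined at bromide 16.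

Step 7. The ring-opened cation at C6 may shed a proton from the doubly allylic C1 (ending, after loss of water, in a p-tolyl ring), or C8 may migrate in place of C11. Fallback: another trigger is used for the same C7-to-C6 shift, without a free cation at C6. Carbinol 10 is treated with N-bromosuccinimide and NaHCO3 in CH2Cl2 at −20 °C. The bromonium ion on C5=C6 is opened by the anti C7–C11 bond (halonium-induced semipinacol ring expansion of a 1-alkenylcycloalkanol) to give the (5S,6R,10R)-β-bromo ketone F2, in which bromine at C5 takes the place of the hydroxyl of 12. Bu3SnH under the conditions of step 9 then removes that bromine, and the route is rejoined at ketone 14, two steps shorter. The price is that the face of attack then rests on rotamer preference alone and not on a hydroxyl–metal tether, so the C6 configuration of this material would have to be correlated with 14 from the epoxide route.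

Step 12. External capture of the bromonium ion by methanol, which by trans-diaxial opening prefers the unwanted C2/C3 pair, may outrun internal delivery, because the hemiketal of the hindered ketone is present only in small amount. Fallback: a true hydroxyl serves as the internal nucleophile. Bromo ketone 16 is reduced with NaBH4 in MeOH at 0 °C to the C7 carbinol F3 (both C7 epimers, each able to place its hydroxyl over C3). N-Bromosuccinimide in CH2Cl2 at 0 °C, with no competing nucleophile, closes the caged bromo ether F4 with the same C2/C3 configuration as 18. Catalytic RuCl3 with NaIO4 in CCl4–MeCN–H2O then oxidises the only ether methine, C7–H (C3 bears no hydrogen), to hemiketal 19, which opens to hydroxy ketone 20.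

**Further compounds**

F1 | step 11 | (6S,10R)-3,11,11-trimethyl-7-oxospiro[5.5]undec-2-en-10-yl trifluoromethanesulfonate | O=C1CC[C@@H](OS(=O)(=O)C(F)(F)F)C(C)(C)[C@@]12CCC(C)=CC2
F2 | step 7 | (5S,6R,10R)-5-bromo-10-[(tert-butyldimethylsilyl)oxy]-3,11,11-trimethylspiro[5.5]undec-2-en-7-one | O=C1CC[C@@H](O[Si](C)(C)C(C)(C)C)C(C)(C)[C@@]12[C@@H](Br)CC(C)=CC2
F3 | step 12 | (6S,10S)-10-bromo-3,11,11-trimethylspiro[5.5]undec-2-en-7-ol (both C7 epimers, C7 left undefined) | OC1CC[C@H](Br)C(C)(C)[C@@]12CCC(C)=CC2
F4 | step 12 | (2R,3R,6S,10S)-2,10-dibromo-3,11,11-trimethyl-3,7-epoxyspiro[5.5]undecane (both C7 epimers, C7 left undefined) | O1C2CC[C@H](Br)C(C)(C)[C@@]23CC[C@]1(C)[C@H](Br)C3
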